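## Retrosynthetic overview

1. Cage numbering: C1 benzoyl bridgehead, C2 and C4 ketones on either side of quaternary C3, C5 geranyl bridgehead, C6 CH2, C7 CH, C8 CMe2, C9 bridging ketone, C10 CH2 (C7 to C11), C11 cyclopentane CH; ring A = C1–C9–C5–C6–C7–C8, ring B = C1–C2–C3–C4–C5–C9.
2. Feature used: C1 is the α-carbon of the ring-A ketone C9 that lies next to the gem-dimethyl carbon C8, and it is bonded through C2 to C3, which carries two carbonyl carbons (C2, C4) and is therefore a malonate carbon. The seven-membered ring C1–C2–C3–C11–C10–C7–C8 is cis-fused to the cyclopentane, so adding the second methyl to C8 of a C1=C8 enone gives exactly the C1 enolate that can be acylated by the C3 ester cis to C10.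
3. Disconnections: C1–COPh (bridgehead acylation); C4–C5 (aldol of the C5 enolate onto a C4 aldehyde); C5–geranyl (enolate alkylation); C8–CH3 with C1–C2 (cuprate addition–Dieckmann); ring A from a C7 aldehyde and methyl vinyl ketone; C3–C11 by iminium-catalysed malonate Michael cyclisation.
4. Ring order: cyclopentane (step 5), ring A (step 8), seven-membered ring (step 10), ring B closing the homoadamantane cage (step 17). C11 and C7 are set by two catalyst-controlled steps, whose facial sense is assigned from the usual shielding model; C3, C1 and C5 follow from ring constraints.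

Key step: step 10

Remark (assumption on the chemistry): C2 (steps 12 to 18), C5 (steps 14 to 16) and the C4 carbinol (steps 17 and 18) are transient stereocentres that are later oxidised or re-enolised; they are carried as unassigned epimers and left open in the SMILES. C8 of 14 is drawn trans to the C7 side chain.

## Route

Step 1
Reactants: 1 methyl 3,3-dimethylpent-4-enoate
Product: 2 3,3-dimethylpent-4-en-1-ol
Conditions: LiAlH4, Et2O, 0 °C
Reagents that add atoms: none
Why: LiAlH4 reduction of an ester to the primary alcohol; the isolated vinyl group is inert to hydride.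

Step 2
Reactants: 2 3,3-dimethylpent-4-en-1-ol
Product: 3 5-iodo-3,3-dimethylpent-1-ene
Conditions: I2, PPh3, imidazole, CH2Cl2, 0 °C to rt
Reagents that add atoms: iodine, II
Why: Appel-type iodination, in which iodide displaces the oxyphosphonium group from the unhindered primary carbon by SN2.

Step 3
Reactants: 3 5-iodo-3,3-dimethylpent-1-ene; 4 dimethyl malonate
Product: 5 dimethyl 2-(3,3-dimethylpent-4-en-1-yl)malonate
Conditions: NaH, 4 (3 equiv), THF/DMF, 0 to 60 °C
Reagents that add atoms: none
Why: Malonic ester alkylation; the sodium enolate of 4, used in excess to suppress dialkylation, displaces iodide from a primary carbon whose neighbour is a CH2 (SN2).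

Step 4
Reactants: 5 dimethyl 2-(3,3-dimethylpent-4-en-1-yl)malonate; 6 (E)-but-2-enal
Product: 7 dimethyl 2-[(4E)-3,3-dimethyl-6-oxohex-4-en-1-yl]malonate
Conditions: second-generation Hoveyda–Grubbs catalyst RuCl2(H2IMes)(=CH-C6H4-2-O-i-Pr) (5 mol %), 6 (5 equiv), CH2Cl2, 40 °C
Reagents that add atoms: none
Why: Olefin cross-metathesis; the vinyl group on the quaternary carbon does not homodimerise, the enal partner dimerises only slowly, and the conjugated E-enal is the thermodynamic product.

Step 5
Reactants: 7 dimethyl 2-[(4E)-3,3-dimethyl-6-oxohex-4-en-1-yl]malonate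
Product: 8 dimethyl (2R)-3,3-dimethyl-2-(2-oxoethyl)cyclopentane-1,1-dicarboxylate
Conditions: (R)-α,α-bis[3,5-bis(trifluoromethyl)phenyl]prolinol trimethylsilyl ether (20 mol %), EtOH, 0 °C to rt
Reagents that add atoms: none
Why: Iminium-catalysed intramolecular Michael addition of the malonate to the enal (5-exo-trig, helped by the gem-dimethyl group); on the E, s-trans iminium ion the diarylsilyloxymethyl group of the R catalyst shields one face, so the malonate carbon adds to the other face of C11 and sets it R.

Step 6
Reactants: 8 dimethyl (2R)-3,3-dimethyl-2-(2-oxoethyl)cyclopentane-1,1-dicarboxylate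
Product: 10 dimethyl (2R)-3,3-dimethyl-2-(3-oxopropyl)cyclopentane-1,1-dicarboxylate, via methyl enol ether 9 (not isolated)
Conditions: Ph3P(CH2OMe)Cl, KN(SiMe3)2, THF, −78 to 0 °C; then 2 M HCl, THF, rt
Reagents that add atoms: (methoxymethyl)triphenylphosphonium chloride, [Cl-].COC[P+](c1ccccc1)(c1ccccc1)c1ccccc1; water, O
Why: Wittig methoxymethylenation followed by acid hydrolysis of the enol ether is the standard one-carbon homologation of an aldehyde; C11 is not enolisable and the quaternary diester is untouched.

Step 7
Reactants: 10 dimethyl (2R)-3,3-dimethyl-2-(3-oxopropyl)cyclopentane-1,1-dicarboxylate; 11 methyl vinyl ketone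
Product: 12 dimethyl (2R)-2-[(2S)-2-formyl-5-oxohexyl]-3,3-dimethylcyclopentane-1,1-dicarboxylate
Conditions: (S)-2-[methoxy(diphenyl)methyl]pyrrolidine (5 mol %), ethyl 3,4-dihydroxybenzoate (20 mol %), neat, 4 °C
Reagents that add atoms: none
Why: Enamine-catalysed Michael addition of the aldehyde to the vinyl ketone; the E anti-enamine of the S catalyst is attacked on the face away from the diphenylmethoxymethyl group, which sets C7 as S independently of the remote C11 centre and avoids any SN2 displacement at the neopentyl-type C10.

Step 8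
Reactants: 12 dimethyl (2R)-2-[(2S)-2-formyl-5-oxohexyl]-3,3-dimethylcyclopentane-1,1-dicarboxylate
Product: 13 dimethyl (2R)-3,3-dimethyl-2-{[(1S)-4-oxocyclohex-2-en-1-yl]methyl}cyclopentane-1,1-dicarboxylate
Conditions: LiOH·H2O (0.2 equiv), i-PrOH, rt
Reagents that add atoms: none
Why: Intramolecular aldol condensation (the closing stage of a Robinson annulation) of the methyl ketone onto the aldehyde forms ring A as the conjugated enone; cyclisation of the methyl enolate should be faster than enolisation at C7.

Step 9
Reactants: 13 dimethyl (2R)-3,3-dimethyl-2-{[(1S)-4-oxocyclohex-2-en-1-yl]methyl}cyclopentane-1,1-dicarboxylate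
Product: 15 dimethyl (2R)-3,3-dimethyl-2-{[(1S)-2-methyl-4-oxocyclohex-2-en-1-yl]methyl}cyclopentane-1,1-dicarboxylate, via trimethylsilyl enol ether 14 (not isolated)
Conditions: Me2CuLi (from MeLi, CuI), Me3SiCl, THF, −78 °C; Et3N, pentane work-up; then Pd(OAc)2 (1.1 equiv), MeCN, rt
Reagents that add atoms: lithium dimethylcuprate, [Li+].C[Cu-]C; chlorotrimethylsilane, C[Si](C)(C)Cl (its atoms stay only in 14)
Why: Silyl-chloride-accelerated Gilman conjugate addition puts the first methyl on C8 with the enolate trapped at once as its silyl enol ether, so no premature acylation can occur, and Saegusa–Ito oxidation (β-hydride elimination toward C8) restores the C1=C8 double bond, now methyl-substituted, without touching C7.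

Step 10
Reactants: 15 dimethyl (2R)-3,3-dimethyl-2-{[(1S)-2-methyl-4-oxocyclohex-2-en-1-yl]methyl}cyclopentane-1,1-dicarboxylate
Product: 17 tricyclic β-diketone ester (C2/C9 ketones; C1–H; CO2Me = C4 on C3 trans to C10; cyclopentane cis-fused to the new seven-membered ring; C7 S; C11 R), via lithium enolate 16 (not isolated)
Conditions: Me2CuLi (from MeLi, CuI; 3 equiv), Et2O, −30 to 0 °C; then THF, HMPA, 0 to 45 °C; aq. NH4Cl
Reagents that add atoms: lithium dimethylcuprate, [Li+].C[Cu-]C
Why: Me2CuLi transfers methyl to C8 of the β-methyl enone (1,4-addition through the copper π-complex), leaving enolate 16 with its nucleophilic carbon fixed at C1, a regiochemistry that deprotonation of the 3,3-dimethyl ketone (C5 favoured) could not give. On warming in THF/HMPA this enolate adds to an ester carbonyl on C3 and expels methoxide (Dieckmann-type acylation; the closest known type is the tandem cuprate conjugate addition–intramolecular enolate acylation), a 7-exo-trig closure of ring C1–C2–C3–C11–C10–C7–C8 that is pulled forward because the methoxide deprotonates C1 of the β-diketone formed. The new bond at C1 must be cis to C7–C10, since the one-carbon C8 bridge of the resulting bicyclo[4.3.1]decane allows nothing else, so C1 is fixed by the tether. C3 becomes stereogenic through the choice between its diastereotopic esters: in this bicycle the C11–C3 bond lies opposite the C8 bridge and is close to eclipsed, which fits the ester cis to C10 (cis-fused cyclopentane, torsion below about 45°) but not the trans ester (75° or more), so C11 controls C3. The step needs 1,4- over 1,2-addition and no attack of the reagent on the esters, both normal for a Gilman reagent, and closure before the enolate is quenched, which the aprotic medium and the irreversible diketonate formation should secure.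

Step 11
Reactants: 17 tricyclic β-diketone ester
Product: 18 C9 methyl enol ether of 17 (C9(OMe)=C1 conjugated to the C2 ketone; C4 ester unchanged)
Conditions: HC(OMe)3, TsOH·H2O (cat.), MeOH, 40 °C
Reagents that add atoms: trimethyl orthoformate, COC(OC)OC
Why: Acid-catalysed enol etherification of an unsymmetrical β-diketone occurs at the less hindered carbonyl, here C9 (next to the C5 methylene) rather than C2 (next to quaternary C3), as with 4,4-dimethylcyclohexane-1,3-dione; this masks C9, which hydride would otherwise attack before C2.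

Step 12
Reactants: 18 C9 methyl enol ether of 17
Product: 19 diol (C2 secondary alcohol; C4 primary alcohol; C9 methyl enol ether retained)
Conditions: LiAlH4, THF, 0 °C to rt; aq. potassium sodium tartrate work-up
Reagents that add atoms: none
Why: LiAlH4 adds 1,2 to the vinylogous ester carbonyl (first stage of a Stork–Danheiser sequence) and reduces the C4 ester to the primary alcohol, while the enol ether survives the non-acidic work-up.

Step 13
Reactants: 19 diol
Product: 21 C9 ketone bearing tert-butyldimethylsilyl ethers at C2–O and C4–O, via bis-silyl methyl enol ether 20 (not isolated)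
Conditions: t-BuMe2SiOTf, 2,6-lutidine, CH2Cl2, 0 °C to rt; then PPTS, acetone/H2O, rt
Reagents that add atoms: tert-butyldimethylsilyl triflate, CC(C)(C)[Si](C)(C)OS(=O)(=O)C(F)(F)F; water, O
Why: The silyl triflate silylates the hindered C2 hydroxyl and the primary C4 hydroxyl, and mild aqueous acid then hydrolyses only the enol ether, with C1 protonated on the one face the bridge allows; loss of the β-silyloxy group is disfavoured because it would give a C1=C2 bridgehead enone.

Step 14
Reactants: 21 C9 ketone bis-silyl ether; 22 geranyl bromide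
Product: 23 C5-geranyl ketone (C5 epimers)
Conditions: LiN(i-Pr)2, THF, −78 °C; then 22, DMPU, −78 to −20 °C
Reagents that add atoms: none
Why: Kinetic deprotonation occurs at the C5 methylene rather than at the hindered tertiary C1–H, and the lithium enolate is alkylated by the allylic bromide (SN2).

Step 15
Reactants: 23 C5-geranyl ketone
Product: 24 C4 primary alcohol (C2 silyl ether retained)
Conditions: HF·pyridine, pyridine, THF, 0 °C to rt
Reagents that add atoms: none
Why: Buffered HF·pyridine cleaves the primary silyl ether much faster than the shielded secondary one at C2 (steric selectivity of silyl ether cleavage).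

Step 16
Reactants: 24 C4 primary alcohol
Product: 25 C4 aldehyde (non-enolisable; on C3)
Conditions: Dess–Martin periodinane, CH2Cl2, rt
Reagents that add atoms: none
Why: Dess–Martin oxidation of the primary alcohol (free or in equilibrium with its hemiketal to C9) to the aldehyde under conditions that leave the geranyl alkenes and the silyl ether alone.

Step 17
Reactants: 25 C4 aldehyde
Product: 26 homoadamantane aldol (C4 carbinol; C9 ketone; C2 silyl ether; C5 geranyl)
Conditions: NaOEt (0.5 equiv), EtOH, 0 °C to rt; aq. NH4Cl
Reagents that add atoms: none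
Why: Intramolecular aldol addition under equilibrating ethoxide; the C5 enolate, the only one that can reach an electrophile, adds to the C4 aldehyde held over ring A on C3, closing ring B (6-enolexo-exo-trig) and the cage, and C5 can only bond on the face that carries C2 and C10, so its configuration is dictated by the cage.

Step 18
Reactants: 26 homoadamantane aldol
Product: 27 C2,C4-diol C9-ketone
Conditions: aq. HF (48 %), MeCN, rt
Reagents that add atoms: none
Why: Aqueous HF removes the remaining hindered silyl ether under acidic conditions that cannot trigger retro-aldol cleavage of the β-hydroxy ketone.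

Step 19
Reactants: 27 C2,C4-diol C9-ketone
Product: 28 2,4,9-trione with C1–H (debenzoyl target)
Conditions: Dess–Martin periodinane (3 equiv), CH2Cl2, rt
Reagents that add atoms: none
Why: Dess–Martin oxidation of both secondary alcohols gives the non-enolisable trione under near-neutral conditions that avoid retro-Claisen cleavage.

Step 20
Reactants: 28 2,4,9-trione; 29 benzoyl chloride
Product: 30 CNP0168637.1 (target)
Conditions: lithium 2,2,6,6-tetramethylpiperidide (from the amine, n-BuLi), THF, −78 °C; then 29, −78 to −40 °C
Reagents that add atoms: none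
Why: Bridgehead lithiation–acylation as used on bicyclo[3.3.1]nonane-trione cores; C1–H is the only acidic proton left, the hindered amide does not add to the ketones, and the bridgehead anion, which cannot become a planar enolate, is acylated on carbon with retention because the cage allows no other geometry.

## Compound list

1 | methyl 3,3-dimethylpent-4-enoate | COC(=O)CC(C)(C)C=C | starting material
2 | 3,3-dimethylpent-4-en-1-ol | OCCC(C)(C)C=C | intermediate
3 | 5-iodo-3,3-dimethylpent-1-ene | ICCC(C)(C)C=C | intermediate
4 | dimethyl malonate | COC(=O)CC(=O)OC | starting material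
5 | dimethyl 2-(3,3-dimethylpent-4-en-1-yl)malonate | COC(=O)C(CCC(C)(C)C=C)C(=O)OC | intermediate
6 | (E)-but-2-enal | C/C=C/C=O | starting material
7 | dimethyl 2-[(4E)-3,3-dimethyl-6-oxohex-4-en-1-yl]malonate | COC(=O)C(CCC(C)(C)/C=C/C=O)C(=O)OC | intermediate
8 | dimethyl (2R)-3,3-dimethyl-2-(2-oxoethyl)cyclopentane-1,1-dicarboxylate | COC(=O)C1(C(=O)OC)CCC(C)(C)[C@H]1CC=O | intermediate
9 | dimethyl (2R)-2-(3-methoxyprop-2-en-1-yl)-3,3-dimethylcyclopentane-1,1-dicarboxylate (E/Z mixture; not isolated) | COC(=O)C1(C(=O)OC)CCC(C)(C)[C@H]1CC=COC | intermediate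
10 | dimethyl (2R)-3,3-dimethyl-2-(3-oxopropyl)cyclopentane-1,1-dicarboxylate | COC(=O)C1(C(=O)OC)CCC(C)(C)[C@H]1CCC=O | intermediate
11 | methyl vinyl ketone | CC(=O)C=C | starting material
12 | dimethyl (2R)-2-[(2S)-2-formyl-5-oxohexyl]-3,3-dimethylcyclopentane-1,1-dicarboxylate | COC(=O)C1(C(=O)OC)CCC(C)(C)[C@H]1C[C@@H](C=O)CCC(C)=O | intermediate
13 | dimethyl (2R)-3,3-dimethyl-2-{[(1S)-4-oxocyclohex-2-en-1-yl]methyl}cyclopentane-1,1-dicarboxylate | COC(=O)C1(C(=O)OC)CCC(C)(C)[C@H]1C[C@@H]2CCC(=O)C=C2 | intermediate
14 | dimethyl (2R)-3,3-dimethyl-2-{[(1S,2S)-2-methyl-4-(trimethylsilyloxy)cyclohex-3-en-1-yl]methyl}cyclopentane-1,1-dicarboxylate (trans; not isolated) | COC(=O)C1(C(=O)OC)CCC(C)(C)[C@H]1C[C@@H]2CCC(O[Si](C)(C)C)=C[C@H]2C | intermediate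
15 | dimethyl (2R)-3,3-dimethyl-2-{[(1S)-2-methyl-4-oxocyclohex-2-en-1-yl]methyl}cyclopentane-1,1-dicarboxylate (key-step precursor) | COC(=O)C1(C(=O)OC)CCC(C)(C)[C@H]1C[C@@H]2CCC(=O)C=C2C | intermediate
16 | lithium (4S)-4-{[(1R)-2,2-bis(methoxycarbonyl)-5,5-dimethylcyclopentyl]methyl}-3,3-dimethylcyclohex-1-en-1-olate (C1 enolate; not isolated) | COC(=O)C1(C(=O)OC)CCC(C)(C)[C@H]1C[C@@H]2CCC(O[Li])=CC2(C)C | intermediate
17 | tricyclic β-diketone ester: ring A (C9 ketone, C8 gem-dimethyl) bridged from C1 to C7 by C2(=O)–C3–C11–C10; cyclopentane cis-fused at C3–C11; CO2Me (C4) on C3 trans to C10; C7 S, C11 R (key-step product) | COC(=O)[C@]12CCC(C)(C)[C@H]1C[C@@H]3CCC(=O)[C@H](C2=O)C3(C)C | intermediate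
18 | C9 methyl enol ether of 17 (C9(OMe)=C1, C2 ketone, C4 methyl ester) | COC(=O)[C@]12CCC(C)(C)[C@H]1C[C@@H]3CCC(OC)=C(C2=O)C3(C)C | intermediate
19 | diol: C2 secondary alcohol (epimer not assigned), C4 primary alcohol, C9 methyl enol ether | OC[C@]12CCC(C)(C)[C@H]1C[C@@H]3CCC(OC)=C(C2O)C3(C)C | intermediate
20 | bis(tert-butyldimethylsilyl) ether of 19 (not isolated) | CC(C)(C)[Si](C)(C)OC[C@]12CCC(C)(C)[C@H]1C[C@@H]3CCC(OC)=C(C2O[Si](C)(C)C(C)(C)C)C3(C)C | intermediate
21 | C9 ketone with C1–H, C5 H2, silyl ethers at C2–O and C4–O | CC(C)(C)[Si](C)(C)OC[C@]12CCC(C)(C)[C@H]1C[C@@H]3CCC(=O)[C@H](C2O[Si](C)(C)C(C)(C)C)C3(C)C | intermediate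
22 | geranyl bromide, (2E)-1-bromo-3,7-dimethylocta-2,6-diene | CC(C)=CCC/C(C)=C/CBr | starting material
23 | C5-geranyl derivative of 21 (C5 epimers) | CC(C)(C)[Si](C)(C)OC[C@]12CCC(C)(C)[C@H]1C[C@@H]3CC(C/C=C(\C)CCC=C(C)C)C(=O)[C@H](C2O[Si](C)(C)C(C)(C)C)C3(C)C | intermediate
24 | C4 primary alcohol (C2 silyl ether, C9 ketone, C5 geranyl) | OC[C@]12CCC(C)(C)[C@H]1C[C@@H]3CC(C/C=C(\C)CCC=C(C)C)C(=O)[C@H](C2O[Si](C)(C)C(C)(C)C)C3(C)C | intermediate
25 | C4 aldehyde (C2 silyl ether, C9 ketone, C5 geranyl) | O=C[C@]12CCC(C)(C)[C@H]1C[C@@H]3CC(C/C=C(\C)CCC=C(C)C)C(=O)[C@H](C2O[Si](C)(C)C(C)(C)C)C3(C)C | intermediate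
26 | homoadamantane aldol: C4 carbinol, C9 ketone, C2 silyl ether, C5 geranyl bridgehead, C1–H | CC(C)=CCC/C(C)=C/C[C@@]12C[C@H]3C[C@@H]4C(C)(C)CC[C@]4(C1O)C(O[Si](C)(C)C(C)(C)C)[C@@H](C2=O)C3(C)C | intermediate
27 | C2,C4-diol C9-ketone of the cage | CC(C)=CCC/C(C)=C/C[C@@]12C[C@H]3C[C@@H]4C(C)(C)CC[C@]4(C1O)C(O)[C@@H](C2=O)C3(C)C | intermediate
28 | 2,4,9-trione with C1–H (debenzoyl target) | CC(C)=CCC/C(C)=C/C[C@@]12C[C@H]3C[C@@H]4C(C)(C)CC[C@]4(C1=O)C(=O)[C@@H](C2=O)C3(C)C | intermediate
29 | benzoyl chloride | O=C(Cl)c1ccccc1 | starting material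
30 | CNP0168637.1 | CC(C)=CCC/C(C)=C/C[C@@]12C[C@H]3C[C@@H]4C(C)(C)CC[C@]4(C1=O)C(=O)[C@@](C(=O)c1ccccc1)(C2=O)C3(C)C | target

## Step count and risks

Total steps: 20. Longest linear sequence: 20 steps (1 to 30); the other components (4, 6, 11, 22, 29) are commercial.

Steps most likely to fail:

Step 10. The enolate carbon C1 lies next to quaternary C8 and the ester lies on quaternary C3, so ring closure may be too slow and the enolate may simply be protonated on work-up, giving only the conjugate adduct. Fallback (sets out from 15, returns at 17): run the cuprate addition with aqueous work-up and isolate dimethyl (2R)-2-{[(1S)-2,2-dimethyl-4-oxocyclohexyl]methyl}-3,3-dimethylcyclopentane-1,1-dicarboxylate F1. The ring is then closed in a separate Claisen condensation under thermodynamic control (KOt-Bu, THF/t-BuOH, reflux). The ketone enolises reversibly toward C5 and C1, only the C1 enolate can reach an ester, and the product is drained off as its β-diketonate, so the regiochemistry is corrected by equilibration and need not be imposed by the conjugate addition.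

Step 17. Under basic conditions the aldol may revert (retro-aldol), the C2 silyloxy group may be lost by elimination through the C1 enolate, or bond formation at the fully substituted C5 may be too slow. Fallback (sets out from 25, returns at 26): treat 25 with Me3SiOTf and Et3N to form the C5=C9 trimethylsilyl enol ether F2, the more substituted, non-bridgehead enol ether. Ring B is then closed by a Lewis-acid-promoted Mukaiyama aldol (BF3·OEt2, CH2Cl2, −78 °C), which activates the aldehyde, is irreversible after silyl transfer and never forms an enolate at C1; aqueous work-up gives 26.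

Step 20. The lithiated bridgehead next to the C8 gem-dimethyl group may react too slowly with the acid chloride, which is then consumed by the amide base. Fallback (sets out from 28, returns at 30): quench the lithiated trione with I2 to give the C1 bridgehead iodide F3, carry out iodine–magnesium exchange with i-PrMgCl·LiCl at −78 °C and add benzaldehyde to give the C1 hydroxy(phenyl)methyl trione F4, then oxidise with Dess–Martin periodinane to 30. Small electrophiles (iodine, then an aldehyde) replace the acid chloride.

## Further compounds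

F1 | step 10 | dimethyl (2R)-2-{[(1S)-2,2-dimethyl-4-oxocyclohexyl]methyl}-3,3-dimethylcyclopentane-1,1-dicarboxylate | COC(=O)C1(C(=O)OC)CCC(C)(C)[C@H]1C[C@@H]2CCC(=O)CC2(C)C
F2 | step 17 | C5=C9 trimethylsilyl enol ether of aldehyde 25 | O=C[C@]12CCC(C)(C)[C@H]1C[C@@H]3CC(C/C=C(\C)CCC=C(C)C)=C(O[Si](C)(C)C)[C@H](C2O[Si](C)(C)C(C)(C)C)C3(C)C
F3 | step 20 | C1 bridgehead iodide of trione 28 | CC(C)=CCC/C(C)=C/C[C@@]12C[C@H]3C[C@@H]4C(C)(C)CC[C@]4(C1=O)C(=O)[C@@](I)(C2=O)C3(C)C
F4 | step 20 | C1 hydroxy(phenyl)methyl trione (carbinol epimers) | CC(C)=CCC/C(C)=C/C[C@@]12C[C@H]3C[C@@H]4C(C)(C)CC[C@]4(C1=O)C(=O)[C@@](C(O)c1ccccc1)(C2=O)C3(C)C
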